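The route opens ring C at C3–C4, an acyloin bond: the C3 carbinol lies next to the C4 aryl ketone. In one operation a chiral triazolium carbene should turn the aryl aldehyde (future C4) of an open dialdehyde into an acyl anion equivalent that attacks the second aldehyde (future C3). This closes ring C and fixes C3, while C2, an α-aryl-α-aryloxy aldehyde carbon in the open form, racemises so that one enantiomer is funnelled through. The precursor is racemic 2-[3,4-bis(benzyloxy)phenyl]-2-(2-formyl-3,5-dimethoxyphenoxy)acetaldehyde, reached by branched O-allylation and alkene cleavage; acetylation and one BCl3 deprotection complete the target.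

Key step: step 4

Remark (assumption): the sense of induction of the carbene catalyst in step 4 cannot be predicted with confidence. The catalyst enantiomer that delivers (2R,3R) is to be fixed in a first run; both enantiomers are available.

Remark: the target is (2R,3R), i.e. 2,3-trans, and all structures below were drawn to match it. The precursor keeps two benzyl and two methyl ethers. O7 must end as a methyl ether, and O5, chelated to C4=O in the product, is the one methyl ether that BCl3 removes together with the benzyl groups. Dialdehyde 8 is generated from the stable vinyl ether 6 and cyclised without storage.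

Step 1
Reactants: 1 3,4-bis(benzyloxy)benzaldehyde; 2 vinylmagnesium bromide
Product: 4 rac-tert-butyl 1-[3,4-bis(benzyloxy)phenyl]prop-2-en-1-yl carbonate, via bromomagnesium alkoxide 3 (not isolated)
Conditions: 2 (1.1 equiv), THF, –78 → 0 °C; then Boc2O (1.2 equiv), 0 °C → rt; H2O quench
Reagents that add atoms: di-tert-butyl dicarbonate, CC(C)(C)OC(=O)OC(=O)OC(C)(C)C
Why: Grignard 1,2-addition to the aldehyde followed by O-acylation of the magnesium alkoxide with Boc2O in the same flask is routine and gives the branched allylic carbonate directly; the new centre is racemic, as the later dynamic resolution requires.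

Step 2
Reactants: 4 rac-tert-butyl 1-[3,4-bis(benzyloxy)phenyl]prop-2-en-1-yl carbonate; 5 2-hydroxy-4,6-dimethoxybenzaldehyde
Product: 6 rac-2-({1-[3,4-bis(benzyloxy)phenyl]prop-2-en-1-yl}oxy)-4,6-dimethoxybenzaldehyde
Conditions: [Cp*Ru(MeCN)3]PF6 (5 mol%), 2,2'-bipyridine (5 mol%), THF, rt
Reagents that add atoms: none
Why: Ruthenium-catalysed allylic etherification (Tsuji–Trost-type substitution through a Cp*Ru η3-allyl cation): ionisation releases CO2 and tert-butoxide, which deprotonates the phenol, and the aryloxide attacks the aryl-bearing allyl terminus, the known branched preference of Cp*Ru catalysts with aryl-substituted allyl carbonates; the ether carbon is formed racemic on purpose.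

Step 3
Reactants: 6 rac-2-({1-[3,4-bis(benzyloxy)phenyl]prop-2-en-1-yl}oxy)-4,6-dimethoxybenzaldehyde
Product: 8 rac-2-[3,4-bis(benzyloxy)phenyl]-2-(2-formyl-3,5-dimethoxyphenoxy)acetaldehyde, via vicinal diol 7 (not isolated)
Conditions: OsO4 (2 mol%), NaIO4 (4 equiv), 2,6-lutidine (2 equiv), dioxane–H2O 3:1, rt; crude product used at once
Reagents that add atoms: osmium tetroxide, O=[Os](=O)(=O)=O (catalytic oxygen carrier); sodium periodate, [Na+].[O-]I(=O)(=O)=O (terminal oxidant supplying the oxygen)
Why: Lemieux–Johnson oxidation: the terminal alkene is the only site that OsO4 dihydroxylates and periodate cleaves the glycol to the aldehyde, while the aryl aldehyde and the ethers are untouched and lutidine limits over-oxidation; the centre α to the new aldehyde stays racemic and labile, as intended.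

Step 4
Reactants: 8 rac-2-[3,4-bis(benzyloxy)phenyl]-2-(2-formyl-3,5-dimethoxyphenoxy)acetaldehyde
Product: 9 (2R,3R)-2-[3,4-bis(benzyloxy)phenyl]-3-hydroxy-5,7-dimethoxychroman-4-one
Conditions: chiral aminoindanol-derived N-C6F5 triazolium tetrafluoroborate (10 mol%), i-Pr2NEt (0.5 equiv), toluene (0.02 M), rt, Ar
Reagents that add atoms: none
Why: Proposed new method: the free carbene adds to the aryl aldehyde (future C4), proton transfer gives the Breslow intermediate, this acyl anion equivalent attacks the aliphatic aldehyde carbon (future C3) to make the C3–C4 bond, and collapse of the adduct releases the carbene and leaves the C4 ketone beside the C3 carbinol. The closest known reaction types are chiral triazolium-catalysed intramolecular crossed benzoin cyclisations of salicylaldehyde-derived keto aldehydes to 3-hydroxychroman-4-ones and carbene-catalysed dynamic kinetic resolutions of base-labile α-centres; an aldehyde acceptor carrying a racemising α-aryloxy-α-aryl centre has not been shown. Ring C closes 6-exo-trig, the C4 nucleophile attacking the C3 carbonyl whose oxygen stays outside the ring. C3 is set by the catalyst, which exposes one face of the acceptor carbonyl, and is backed up by thermodynamics, because this carbinol is α to the new ketone and can epimerise to the trans-diequatorial isomer; C2 is selected and not created, since the catalyst-bound intermediate should close faster on the enantiomer that places the 2-aryl group pseudo-equatorial in the favoured transition state while i-Pr2NEt returns the slower enantiomer to the racemate through the enol. The step needs chemoselectivity for carbene addition at the aryl aldehyde (a Breslow intermediate at C3 could expel the aryloxide) and for benzoin over 5-exo aldol closure: the α,α-disubstituted C3 aldehyde is a reluctant carbene acceptor but a good electrophile, carbene addition and benzoin formation are reversible so material should drain to the conjugated aryl ketone, and the weak base keeps the enolate concentration low.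

Step 5
Reactants: 9 (2R,3R)-2-[3,4-bis(benzyloxy)phenyl]-3-hydroxy-5,7-dimethoxychroman-4-one
Product: 10 (2R,3R)-2-[3,4-bis(benzyloxy)phenyl]-5,7-dimethoxy-4-oxochroman-3-yl acetate
Conditions: Ac2O, pyridine, DMAP (cat.), CH2Cl2, 0 °C → rt
Reagents that add atoms: acetic anhydride, CC(=O)OC(C)=O
Why: DMAP-catalysed O-acylation (nucleophilic catalysis) of the only free hydroxyl; no stereocentre is formed and the trans-2,3 arrangement, being the thermodynamic one, is not at risk under pyridine.

Step 6
Reactants: 10 (2R,3R)-2-[3,4-bis(benzyloxy)phenyl]-5,7-dimethoxy-4-oxochroman-3-yl acetate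
Product: 11 3-O-acetylpadmatin, (2R,3R)-2-(3,4-dihydroxyphenyl)-5-hydroxy-7-methoxy-4-oxochroman-3-yl acetate
Conditions: BCl3 (6 equiv), C6HMe5 (5 equiv), CH2Cl2, –78 → 0 °C; then pH 7 buffer
Reagents that add atoms: none
Why: Lewis-acid ether cleavage: BCl3 bound to the C4 carbonyl cleaves only the methyl ether held in the six-membered chelate (O5) and also cleaves the two benzyl aryl ethers, with pentamethylbenzene trapping the benzyl cations, while the non-chelated 7-methyl ether and the acetate should survive at or below 0 °C; no bond to C2 or C3 is broken.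

Compound list
1 | 3,4-bis(benzyloxy)benzaldehyde | O=Cc1ccc(OCc2ccccc2)c(OCc2ccccc2)c1 | starting material
2 | vinylmagnesium bromide | C=C[Mg]Br | starting material
3 | bromomagnesium 1-[3,4-bis(benzyloxy)phenyl]prop-2-en-1-olate (racemic) | C=CC(O[Mg]Br)c1ccc(OCc2ccccc2)c(OCc2ccccc2)c1 | intermediate
4 | tert-butyl 1-[3,4-bis(benzyloxy)phenyl]prop-2-en-1-yl carbonate (racemic) | C=CC(OC(=O)OC(C)(C)C)c1ccc(OCc2ccccc2)c(OCc2ccccc2)c1 | intermediate
5 | 2-hydroxy-4,6-dimethoxybenzaldehyde | O=Cc1c(O)cc(OC)cc1OC | starting material
6 | 2-({1-[3,4-bis(benzyloxy)phenyl]prop-2-en-1-yl}oxy)-4,6-dimethoxybenzaldehyde (racemic) | COc1cc(OC)c(C=O)c(c1)OC(C=C)c1ccc(OCc2ccccc2)c(OCc2ccccc2)c1 | intermediate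
7 | 2-({1-[3,4-bis(benzyloxy)phenyl]-2,3-dihydroxypropyl}oxy)-4,6-dimethoxybenzaldehyde (mixture of stereoisomers) | COc1cc(OC)c(C=O)c(c1)OC(C(O)CO)c1ccc(OCc2ccccc2)c(OCc2ccccc2)c1 | intermediate
8 | 2-[3,4-bis(benzyloxy)phenyl]-2-(2-formyl-3,5-dimethoxyphenoxy)acetaldehyde (racemic) | COc1cc(OC)c(C=O)c(c1)OC(C=O)c1ccc(OCc2ccccc2)c(OCc2ccccc2)c1 | intermediate
9 | (2R,3R)-2-[3,4-bis(benzyloxy)phenyl]-3-hydroxy-5,7-dimethoxychroman-4-one | COc1cc(OC)c2c(c1)O[C@H](c1ccc(OCc3ccccc3)c(OCc3ccccc3)c1)[C@@H](O)C2=O | intermediate
10 | (2R,3R)-2-[3,4-bis(benzyloxy)phenyl]-5,7-dimethoxy-4-oxochroman-3-yl acetate | COc1cc(OC)c2c(c1)O[C@H](c1ccc(OCc3ccccc3)c(OCc3ccccc3)c1)[C@@H](OC(C)=O)C2=O | intermediate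
11 | 3-O-acetylpadmatin, (2R,3R)-2-(3,4-dihydroxyphenyl)-5-hydroxy-7-methoxy-4-oxochroman-3-yl acetate | COc1cc(O)c2c(c1)O[C@H](c1ccc(O)c(O)c1)[C@@H](OC(C)=O)C2=O | target

Total step count: 6. Longest linear sequence: 6 steps (1 → 4 → 6 → 8 → 9 → 10 → 11).

Steps most likely to fail

Step 4 (proposed new method). The carbene may add to the more electrophilic aliphatic aldehyde and then lose the aryloxide in an irreversible internal redox. Turnover at the doubly ortho-substituted aryl aldehyde may be slow. Discrimination between the C2 enantiomers, or their racemisation, may be insufficient, and aldol closure may compete. The fallback uses known chemistry; it sets out from 1 and returns at 9. Commercial 1-(2-hydroxy-4,6-dimethoxyphenyl)ethan-1-one is protected (NaH, MOMCl, DMF) as 1-[2,4-dimethoxy-6-(methoxymethoxy)phenyl]ethan-1-one F1. Claisen–Schmidt condensation of this ketone with 1 (KOH, EtOH) should give the chalcone (E)-3-[3,4-bis(benzyloxy)phenyl]-1-[2,4-dimethoxy-6-(methoxymethoxy)phenyl]prop-2-en-1-one F2. Juliá–Colonna epoxidation (poly-L-leucine, urea–H2O2, DBU, THF; the antipodal polymer if the sense proves opposite) should give the epoxy ketone {(2R,3S)-3-[3,4-bis(benzyloxy)phenyl]oxiran-2-yl}[2,4-dimethoxy-6-(methoxymethoxy)phenyl]methanone F3. HCl in MeOH then removes the MOM group and the freed phenol opens the oxirane at the benzylic carbon with inversion (6-endo), the classical chalcone-epoxide entry to trans-dihydroflavonols, to give 9.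

Step 2. The electron-rich benzylic allylic ether may re-ionise and isomerise to the linear cinnamyl ether. The hydrogen-bonded phenol may be too weak a nucleophile, and the dimethoxyarene may be C-allylated. The fallback sets out from 5 and returns at 8. Purchased methyl 2-[3,4-bis(benzyloxy)phenyl]acetate is brominated through its silyl ketene acetal (LiHMDS, TMSCl, THF, –78 °C; then NBS) to methyl 2-bromo-2-[3,4-bis(benzyloxy)phenyl]acetate F4. Williamson alkylation of 5 with this bromide (K2CO3, acetone, rt) fixes the ether position by SN2 and should give methyl 2-[3,4-bis(benzyloxy)phenyl]-2-(2-formyl-3,5-dimethoxyphenoxy)acetate F5. LiAlH4 (THF, 0 °C) reduces ester and aldehyde to 2-[3,4-bis(benzyloxy)phenyl]-2-[2-(hydroxymethyl)-3,5-dimethoxyphenoxy]ethan-1-ol F6. Buffered Dess–Martin oxidation of both primary alcohols (DMP, NaHCO3, CH2Cl2) gives 8.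

Step 6. The acetate may be lost, or cleavage of three ethers in one pot may be incomplete or accompanied by Friedel–Crafts benzylation of the electron-rich rings. The fallback sets out from 10 and returns at 11. Hydrogenolysis (H2 1 atm, Pd/C, EtOAc) removes both benzyl groups without forming benzyl cations and should give (2R,3R)-2-(3,4-dihydroxyphenyl)-5,7-dimethoxy-4-oxochroman-3-yl acetate F7. Only the chelated 5-methyl ether then remains to be cleaved with BCl3 (CH2Cl2, –78 → 0 °C), which gives 11.

Further compounds
F1 | step 4 | 1-[2,4-dimethoxy-6-(methoxymethoxy)phenyl]ethan-1-one | COCOc1cc(OC)cc(OC)c1C(C)=O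
F2 | step 4 | (E)-3-[3,4-bis(benzyloxy)phenyl]-1-[2,4-dimethoxy-6-(methoxymethoxy)phenyl]prop-2-en-1-one | COCOc1cc(OC)cc(OC)c1C(=O)/C=C/c1ccc(OCc2ccccc2)c(OCc2ccccc2)c1
F3 | step 4 | {(2R,3S)-3-[3,4-bis(benzyloxy)phenyl]oxiran-2-yl}[2,4-dimethoxy-6-(methoxymethoxy)phenyl]methanone | COCOc1cc(OC)cc(OC)c1C(=O)[C@@H]2O[C@H]2c2ccc(OCc3ccccc3)c(OCc3ccccc3)c2
F4 | step 2 | methyl 2-bromo-2-[3,4-bis(benzyloxy)phenyl]acetate (racemic) | COC(=O)C(Br)c1ccc(OCc2ccccc2)c(OCc2ccccc2)c1
F5 | step 2 | methyl 2-[3,4-bis(benzyloxy)phenyl]-2-(2-formyl-3,5-dimethoxyphenoxy)acetate (racemic) | COC(=O)C(Oc1cc(OC)cc(OC)c1C=O)c1ccc(OCc2ccccc2)c(OCc2ccccc2)c1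
F6 | step 2 | 2-[3,4-bis(benzyloxy)phenyl]-2-[2-(hydroxymethyl)-3,5-dimethoxyphenoxy]ethan-1-ol (racemic) | COc1cc(OC)c(CO)c(c1)OC(CO)c1ccc(OCc2ccccc2)c(OCc2ccccc2)c1
F7 | step 6 | (2R,3R)-2-(3,4-dihydroxyphenyl)-5,7-dimethoxy-4-oxochroman-3-yl acetate | COc1cc(OC)c2c(c1)O[C@H](c1ccc(O)c(O)c1)[C@@H](OC(C)=O)C2=O
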